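**Plan**

1. Carotenoid numbering is used (ε-ring C1–C6 with the stereocentre C6, chain C7–C15 and C15'–C1'). The retrosynthesis cuts first the C8–C9 σ-bond in the middle of the diene C7=C8–C9(CH3)=C10, then C11=C12 and C11'=C12' in the chain half, and C6–C7 in the ring half.
2. The feature that allows the first cut: C7 and C10 each carry one hydrogen where a metal can have been, so the diene is the double protonolysis product of a five-membered titanacycle (Ti, C7, C8, C9, C10) formed from two alkynes, C7≡C8 (terminal, on the ring) and C9≡C10 (methyl-capped, on the chain).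
3. Chain half, forward: farnesyl ylide + C10 dialdehyde (Wittig, C11'=C12') to a C25 aldehyde, then Horner–Wadsworth–Emmons reaction with a but-2-ynyl phosphonate (C11=C12) to the C29 polyenyne.
4. Ring half, forward: CBS reduction of 2,4,4-trimethylcyclohex-2-en-1-one, Johnson–Claisen rearrangement (C6–C7), reduction to the aldehyde, and enol sulfonate elimination to the C11 ethynyl ring.
5. Last step: titanium-mediated reductive cross-coupling of the two alkynes and protonolysis, which should make C8–C9 and both flanking E double bonds in one flask; the alkyne oxidation level and the temporary titanacycle are the only helpers and leave in that flask.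
6. Stereochemistry: C6 comes from the CBS-set carbinol by suprafacial 1,3-transfer in the Claisen step; chain geometry comes from (2E,6E)-farnesyl bromide, the all-E dialdehyde, trans-selective olefination with iodine equilibration, and syn-carbotitanation with retentive protonolysis.

Key step: step 9

Assumption: (2E,6E)-farnesyl bromide and all-E 2,7-dimethylocta-2,4,6-trienedial are used as the commercial, geometrically pure materials.

**Route**

Step 1
Reactants: 1 2,4,4-trimethylcyclohex-2-en-1-one
Product: 2 (1S)-2,4,4-trimethylcyclohex-2-en-1-ol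
Conditions: (R)-1-methyl-3,3-diphenyltetrahydro-1H,3H-pyrrolo[1,2-c][1,3,2]oxazaborole (the (R)-methyl CBS oxazaborolidine, 10 mol %), BH3·SMe2, THF, −20 °C; then MeOH, aq. NH4Cl
Reagents that add atoms: none
Why: Corey–Bakshi–Shibata reduction: the oxazaborolidine–borane complex binds the carbonyl oxygen anti to the larger α-methylvinyl flank and delivers hydride to one face only, which should set the carbinol carbon as S (the centre that later relays its chirality to C6).

Step 2
Reactants: 2 (1S)-2,4,4-trimethylcyclohex-2-en-1-ol
Product: 4 ethyl 2-[(1R)-2,6,6-trimethylcyclohex-2-en-1-yl]acetate, via ketene acetal 3 (not isolated)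
Conditions: MeC(OEt)3 (5 equiv), EtCO2H (cat.), 140 °C, EtOH distilled off
Reagents that add atoms: triethyl orthoacetate, CC(OCC)(OCC)OCC
Why: Johnson–Claisen rearrangement: acid-catalysed exchange and loss of ethanol give ketene acetal 3, whose [3,3]-sigmatropic shift is suprafacial across the cyclohexenyl allyl unit, so the new C6–C7 bond forms on the ring face that carried the C–O bond and the S carbinol centre is translated into the R centre next to the gem-dimethyl carbon while the ring double bond moves to C4=C5.

Step 3
Reactants: 4 ethyl 2-[(1R)-2,6,6-trimethylcyclohex-2-en-1-yl]acetate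
Product: 5 2-[(1R)-2,6,6-trimethylcyclohex-2-en-1-yl]acetaldehyde
Conditions: i-Bu2AlH (1.05 equiv), CH2Cl2, −78 °C; then MeOH, aq. potassium sodium tartrate
Reagents that add atoms: none
Why: Partial reduction of an ester with i-Bu2AlH: the tetrahedral aluminium hemiacetal is stable at −78 °C and collapses to the aldehyde only on work-up, and the stereocentre is β to the carbonyl and cannot epimerise.

Step 4
Reactants: 5 2-[(1R)-2,6,6-trimethylcyclohex-2-en-1-yl]acetaldehyde
Product: 7 (6S)-6-ethynyl-1,5,5-trimethylcyclohex-1-ene, via alkenyl nonaflate 6 (not isolated)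
Conditions: n-C4F9SO2F (1.2 equiv), phosphazene base P2-Et (2.4 equiv), DMF, −30 °C → rt
Reagents that add atoms: none
Why: One-pot enol sulfonylation–elimination of an enolisable aldehyde: the phosphazene base generates the enolate, which is O-sulfonylated to alkenyl nonaflate 6, and a second equivalent of base eliminates nonaflate from C8 and H from C7 to the terminal alkyne without changing the carbon count; the ring stereocentre is not involved and only its CIP descriptor changes (ethynyl outranks the quaternary carbon).

Step 5
Reactants: 8 (2E,6E)-1-bromo-3,7,11-trimethyldodeca-2,6,10-triene ((2E,6E)-farnesyl bromide)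
Product: 9 [(2E,6E)-3,7,11-trimethyldodeca-2,6,10-trien-1-yl]triphenylphosphonium bromide
Conditions: PPh3, toluene, rt
Reagents that add atoms: triphenylphosphine, c1ccc(cc1)P(c1ccccc1)c1ccccc1
Why: SN2 quaternisation of a primary allylic bromide by PPh3, which should leave both trisubstituted E double bonds untouched.

Step 6
Reactants: 9 [(2E,6E)-3,7,11-trimethyldodeca-2,6,10-trien-1-yl]triphenylphosphonium bromide; 10 (2E,4E,6E)-2,7-dimethylocta-2,4,6-trienedial
Product: 12 (2E,4E,6E,8E,10E,14E)-2,7,11,15,19-pentamethylicosa-2,4,6,8,10,14,18-heptaenal, via ylide 11 (not isolated)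
Conditions: 9, n-BuLi, THF, −78 °C; cannulated into 10 (3 equiv), THF, −78 → 0 °C; then I2 (cat.), CH2Cl2, rt, daylight
Reagents that add atoms: none
Why: Wittig olefination: the allylic ylide 11 is added to an excess of the symmetrical dialdehyde so that one formyl group reacts, and the E/Z mixture at the new C11'=C12' bond should be equilibrated to the all-E heptaenal by iodine-catalysed isomerisation.

Step 7
Reactants: 13 1-bromobut-2-yne
Product: 14 diethyl but-2-yn-1-ylphosphonate
Conditions: P(OEt)3, neat, 110 °C, EtBr distilled off
Reagents that add atoms: triethyl phosphite, CCOP(OCC)OCC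
Why: Michaelis–Arbuzov reaction: SN2 attack of phosphorus on the propargylic bromide and dealkylation of the phosphonium intermediate by bromide should give the but-2-ynyl phosphonate.

Step 8
Reactants: 14 diethyl but-2-yn-1-ylphosphonate; 12 (2E,4E,6E,8E,10E,14E)-2,7,11,15,19-pentamethylicosa-2,4,6,8,10,14,18-heptaenal
Product: 16 (4E,6E,8E,10E,12E,14E,18E)-6,11,15,19,23-pentamethyltetracosa-4,6,8,10,12,14,18,22-octaen-2-yne, via lithiated phosphonate 15 (not isolated)
Conditions: 14, LiN(SiMe3)2, THF, −78 °C; then 12, −78 → 0 °C
Reagents that add atoms: none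
Why: Horner–Wadsworth–Emmons olefination with a propargylic phosphonate carbanion, which adds 1,2 to the α-branched polyenal and should eliminate to the trans C11=C12 enyne.

Step 9
Reactants: 16 (4E,6E,8E,10E,12E,14E,18E)-6,11,15,19,23-pentamethyltetracosa-4,6,8,10,12,14,18,22-octaen-2-yne; 7 (6S)-6-ethynyl-1,5,5-trimethylcyclohex-1-ene
Product: 19 (6R)-7',8'-dihydro-ε,ψ-carotene (α-zeacarotene), via titanacyclopropene 17 (not isolated), via titanacyclopentadiene 18 (not isolated)
Conditions: 16, Ti(OiPr)4 (1.2 equiv), i-PrMgCl (2.4 equiv), Et2O–toluene, −78 → −50 °C; then 7 (1.3 equiv), −50 → −30 °C; then H2O, −30 → 0 °C; argon, dark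
Reagents that add atoms: none
Why: Ti(OiPr)4 and two equivalents of i-PrMgCl give diisopropoxy(η2-propene)titanium, a divalent-titanium equivalent that exchanges propene for the C9≡C10 triple bond of 16 to give titanacyclopropene 17; the terminal C7≡C8 triple bond of 7 then inserts into the Ti–C9 bond, which forms the C8–C9 σ-bond, and water finally cleaves both Ti–C bonds with retention. The closest known reaction type is the titanium alkoxide-mediated reductive cross-coupling of an internal alkyne with a terminal alkyne to a stereodefined 1,3-diene. The only ring closed is the temporary five-membered titanacycle 18 (Ti, C7, C8, C9, C10), formed by syn-carbotitanation as a ring expansion from three to five members and opened again by protonolysis, so no ring of the target is made here. No stereocentre is created and C6 is carried through untouched, since no base strong enough to remove the propargylic C6–H remains once the Grignard reagent is consumed; both new double bonds should be E because titanium and the new C–C bond are cis on each alkene inside the metallacycle, so H replaces Ti cis to C9 on C7 and cis to C8 on C10. The step needs cross- over homo-coupling (17 is pre-formed at −50 °C before 7 is added), regiocontrol at both alkynes (the unsubstituted C8 bonds to carbon while the bulky ring-bearing C7 goes to titanium; the small methyl-bearing C9 bonds to carbon while C10 keeps titanium, its Ti–C bond being conjugated with the polyene), and chemoselectivity for the triple bond over the di- and trisubstituted polyene double bonds, which should not displace propene at low temperature.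

**Compound list**

1 | 2,4,4-trimethylcyclohex-2-en-1-one | CC1=CC(C)(C)CCC1=O | starting material
2 | (1S)-2,4,4-trimethylcyclohex-2-en-1-ol | O[C@@H]1C(C)=CC(C)(C)CC1 | intermediate
3 | 1-ethoxy-1-{[(1S)-2,4,4-trimethylcyclohex-2-en-1-yl]oxy}ethene (ketene acetal) | C=C(OCC)O[C@@H]1C(C)=CC(C)(C)CC1 | intermediate
4 | ethyl 2-[(1R)-2,6,6-trimethylcyclohex-2-en-1-yl]acetate | CCOC(=O)C[C@H]1C(C)=CCCC1(C)C | intermediate
5 | 2-[(1R)-2,6,6-trimethylcyclohex-2-en-1-yl]acetaldehyde | O=CC[C@H]1C(C)=CCCC1(C)C | intermediate
6 | 2-[(1R)-2,6,6-trimethylcyclohex-2-en-1-yl]ethenyl nonafluorobutane-1-sulfonate (E/Z mixture) | FC(F)(F)C(F)(F)C(F)(F)C(F)(F)S(=O)(=O)OC=C[C@H]1C(C)=CCCC1(C)C | intermediate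
7 | (6S)-6-ethynyl-1,5,5-trimethylcyclohex-1-ene (same spatial arrangement as C6 of the target; S only by CIP priority) | C#C[C@H]1C(C)=CCCC1(C)C | intermediate
8 | (2E,6E)-1-bromo-3,7,11-trimethyldodeca-2,6,10-triene | CC(C)=CCC/C(C)=C/CC/C(C)=C/CBr | starting material
9 | [(2E,6E)-3,7,11-trimethyldodeca-2,6,10-trien-1-yl]triphenylphosphonium bromide | CC(C)=CCC/C(C)=C/CC/C(C)=C/C[P+](c1ccccc1)(c1ccccc1)c1ccccc1.[Br-] | intermediate
10 | (2E,4E,6E)-2,7-dimethylocta-2,4,6-trienedial | O=C/C(C)=C/C=C/C=C(C)/C=O | starting material
11 | [(2E,6E)-3,7,11-trimethyldodeca-2,6,10-trien-1-ylidene]triphenylphosphorane (ylide) | CC(C)=CCC/C(C)=C/CC/C(C)=C/C=P(c1ccccc1)(c1ccccc1)c1ccccc1 | intermediate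
12 | (2E,4E,6E,8E,10E,14E)-2,7,11,15,19-pentamethylicosa-2,4,6,8,10,14,18-heptaenal | CC(C)=CCC/C(C)=C/CC/C(C)=C/C=C/C(C)=C/C=C/C=C(C)/C=O | intermediate
13 | 1-bromobut-2-yne | CC#CCBr | starting material
14 | diethyl but-2-yn-1-ylphosphonate | CC#CCP(=O)(OCC)OCC | intermediate
15 | lithium salt of diethyl but-2-yn-1-ylphosphonate, carbanion at C1 | [Li+].CC#C[CH-]P(=O)(OCC)OCC | intermediate
16 | (4E,6E,8E,10E,12E,14E,18E)-6,11,15,19,23-pentamethyltetracosa-4,6,8,10,12,14,18,22-octaen-2-yne | CC(C)=CCC/C(C)=C/CC/C(C)=C/C=C/C(C)=C/C=C/C=C(C)/C=C/C#CC | intermediate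
17 | 1,1-diisopropoxy-1-titanacycloprop-2-ene with methyl on C9 and the C26 polyenyl chain on C10 (η2-complex of the triple bond of 16) | CC(C)O[Ti]1(OC(C)C)C(C)=C1/C=C/C(C)=C/C=C/C=C(C)/C=C/C=C(C)/CC/C=C(C)/CCC=C(C)C | intermediate
18 | 1,1-diisopropoxy-1-titanacyclopenta-2,4-diene with the 2,6,6-trimethylcyclohex-2-en-1-yl group on C7, H on C8, methyl on C9 and the C26 polyenyl chain on C10 (ring stereocentre as in 7) | CC(C)O[Ti]1(OC(C)C)C([C@H]2C(C)=CCCC2(C)C)=CC(C)=C1/C=C/C(C)=C/C=C/C=C(C)/C=C/C=C(C)/CC/C=C(C)/CCC=C(C)C | intermediate
19 | (6R)-7',8'-dihydro-ε,ψ-carotene (α-zeacarotene) | CC(C)=CCC/C(C)=C/CC/C(C)=C/C=C/C(C)=C/C=C/C=C(C)/C=C/C=C(C)/C=C/[C@H]1C(C)=CCCC1(C)C | target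

**Count and risks**

Total step count: 9. Longest linear sequence: 5 steps (steps 1, 2, 3, 4, 9).

Step 9 is the riskiest. The low-valent titanium may transfer electrons to, or complex with, the conjugated polyene instead of forming the titanacyclopropene cleanly. The acetylenic C–H of 7 may protonate 17, or the insertion may take the opposite regiochemistry. The fallback sets out from 7 and 16 and comes back at 19, forming the same C8–C9 bond by known chemistry. Hydrozirconation of 7 with Cp2Zr(H)Cl (THF, rt) should give the (E)-alkenylzirconocene chloride F1. In a second flask, 16 is hydrozirconated (Cp2Zr(H)Cl, THF, 40 °C), with zirconium settling on the less hindered methyl-bearing C9, to give the alkenylzirconocene chloride F2. Iodine converts F2 with retention into the (2E)-2-iodo nonaene F3. Negishi coupling of F1 with F3 (ZnCl2, Pd(PPh3)4 as the zerovalent palladium catalyst, THF, rt) should then give 19.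

Step 4 is second. The strong base may cause propargyl–allenyl isomerisation that scrambles C6, aldol self-condensation of 5 may outrun O-sulfonylation, or the reaction may stall at the alkenyl nonaflate. The fallback sets out from 5 and comes back at 7. Condensation with hydrazine hydrate (EtOH, Et3N) should give the hydrazone F4. The Barton vinyl iodide procedure (I2, 1,1,3,3-tetramethylguanidine, Et2O, 0 °C) should convert it into the 1-iodoalkene F5 as an E/Z mixture. Dehydroiodination with NaN(SiMe3)2 (THF, −78 °C) should then give 7.

Step 6 is third. The delocalised allylic ylide may lose the E geometry of the trisubstituted C9'=C10' double bond, both formyl groups may be olefinated, or iodine may fail to drive the new double bond to one isomer. The fallback sets out from 8 and 10 and comes back at 12. A Michaelis–Arbuzov reaction of 8 with P(OEt)3 (110 °C) should give diethyl [(2E,6E)-3,7,11-trimethyldodeca-2,6,10-trien-1-yl]phosphonate F6. Its lithio derivative (n-BuLi, THF–DMPU, −78 °C) is added to an excess of 10 in a Horner–Wadsworth–Emmons reaction. This should be trans-selective at C11'=C12' and should hold the allylic double-bond geometry better at low temperature.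

Further compounds
F1 | step 9 | chlorobis(cyclopentadienyl){(E)-2-[(1R)-2,6,6-trimethylcyclohex-2-en-1-yl]ethenyl}zirconium | Cl[Zr](/C=C/[C@H]1C(C)=CCCC1(C)C)(C1C=CC=C1)C1C=CC=C1
F2 | step 9 | chlorobis(cyclopentadienyl)[(2E,4E,6E,8E,10E,12E,14E,18E)-6,11,15,19,23-pentamethyltetracosa-2,4,6,8,10,12,14,18,22-nonaen-2-yl]zirconium | Cl[Zr](/C(C)=C/C=C/C(C)=C/C=C/C=C(C)/C=C/C=C(C)/CC/C=C(C)/CCC=C(C)C)(C1C=CC=C1)C1C=CC=C1
F3 | step 9 | (2E,4E,6E,8E,10E,12E,14E,18E)-2-iodo-6,11,15,19,23-pentamethyltetracosa-2,4,6,8,10,12,14,18,22-nonaene | I/C(C)=C/C=C/C(C)=C/C=C/C=C(C)/C=C/C=C(C)/CC/C=C(C)/CCC=C(C)C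
F4 | step 4 | 2-[(1R)-2,6,6-trimethylcyclohex-2-en-1-yl]acetaldehyde hydrazone | NN=CC[C@H]1C(C)=CCCC1(C)C
F5 | step 4 | (6R)-6-(2-iodoethenyl)-1,5,5-trimethylcyclohex-1-ene (E/Z mixture) | IC=C[C@H]1C(C)=CCCC1(C)C
F6 | step 6 | diethyl [(2E,6E)-3,7,11-trimethyldodeca-2,6,10-trien-1-yl]phosphonate | CC(C)=CCC/C(C)=C/CC/C(C)=C/CP(=O)(OCC)OCC
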